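**Plan**
- Retrosynthesis: cut the geranyl ether at O6, then the acetate at O4, then C4a–C4 and O2–C3 of the lactone (ring B) together. This leads back to a 2,4,5-trioxygenated benzoic acid and 1,2-butadiene; the exocyclic CH2 that the allene leaves on C4 stands in for the C4 oxygen.
- Enabling feature: C1 sits on C8a, whose ortho neighbours are C8 (oxygen-bearing) and C4a (the only C–H). A carboxylate-directed palladation can therefore only strike C4a, and C4, C3 and the C3 methyl map onto the central, inner and methyl carbons of the allene.
- Forward order: ring A comes from a commercial benzoic acid (oxygen pattern completed by benzylation and Br-to-OMe exchange), ring B is closed in one operation by C–H annulation, then C4=CH2 is cleaved to C4=O.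
- Stereochemistry: in the 1,4-dione, C3–H lies between the C4 ketone and lactone O2 and epimerises freely. One asymmetric transfer hydrogenation with dynamic kinetic resolution sets C4 (catalyst control) and C3 (cis delivery) as 3R,4R.
- Endgame: acetylation of O4, hydrogenolysis of the benzyl ethers, geranylation of O6 alone (O8–H is held in a hydrogen bond to C1=O).

Key step: step 3

Remarks: atoms are numbered as in isochroman-1-one (C1 lactone carbonyl, O2, C3, C4, C4a, C5 to C8, C8a); ring A is the benzene ring, ring B the lactone. The target is the 3,4-cis (3R,4R) isomer with an E (geranyl) double bond. 5-Bromo-2,4-dihydroxybenzoic acid, 1,2-butadiene (a liquefied gas, used in a sealed tube) and geranyl bromide are taken as commercial. Racemates with one stereocentre are drawn without stereodescriptors.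

**Step 1**
Reactants: 1 5-bromo-2,4-dihydroxybenzoic acid
Product: 2 benzyl 2,4-bis(benzyloxy)-5-bromobenzoate
Conditions: BnBr (3.5 equiv), K2CO3 (4 equiv), DMF, 70 °C
Reagents that add atoms: benzyl bromide, BrCc1ccccc1
Why: Williamson ether synthesis on both phenoxides together with O-alkylation of the carboxylate in one pot should give the fully benzylated compound, the hydrogen-bonded 2-OH being the slow site that the excess reagent and the heat take care of.

**Step 2**
Reactants: 2 benzyl 2,4-bis(benzyloxy)-5-bromobenzoate
Product: 5 2,4-bis(benzyloxy)-5-methoxybenzoic acid, via methyl 2,4-bis(benzyloxy)-5-bromobenzoate 3 (not isolated), via methyl 2,4-bis(benzyloxy)-5-methoxybenzoate 4 (not isolated)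
Conditions: NaOMe (6 equiv, 25% in MeOH), CuBr (10 mol%), DMF, 110 °C; then 2 M NaOH, 70 °C; HCl work-up
Reagents that add atoms: sodium methoxide, C[O-].[Na+]; sodium hydroxide, [OH-].[Na+]
Why: Ullmann-type copper-catalysed methoxylation of the aryl bromide (preceded by ester exchange to the methyl ester 3) followed by saponification in the same pot should give the acid, the benzyl aryl ethers being inert to methoxide and hydroxide.

**Step 3**
Reactants: 5 2,4-bis(benzyloxy)-5-methoxybenzoic acid; 6 1,2-butadiene
Product: 7 rac-6,8-bis(benzyloxy)-5-methoxy-3-methyl-4-methylideneisochroman-1-one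
Conditions: Pd(OAc)2 (10 mol%), N-acetylglycine (20 mol%), Cu(OAc)2 (2.2 equiv), KOAc (0.5 equiv), 1,2-butadiene (3 equiv), t-AmOH, sealed tube, 80 °C
Reagents that add atoms: none
Why: Proposed new method: carboxylate-directed concerted metalation–deprotonation by divalent palladium (assisted by the N-acetylglycine ligand) should metalate the single ortho C–H of 5 (the carbon that becomes C4a) to a five-membered palladacycle; 1,2-butadiene then inserts into the aryl–Pd bond with the aryl group going to the central allene carbon (new bond C4a–C4), which gives an η3-allylpalladium carboxylate, and C–O bond formation at the methyl-bearing allyl terminus (new bond O2–C3) releases 7 and zerovalent palladium, which Cu(OAc)2 returns to the divalent state. The closest known reaction types are the heteroannulation of 1,2-dienes by 2-iodobenzoic acids under zerovalent palladium, which runs through the same allylpalladium carboxylate, and the carboxylate-directed ortho-C–H olefination of benzoic acids under divalent palladium; their merger on a free benzoic acid C–H bond is what is proposed. Ring B closes as a (4+2) annulation, the C–O step being a 6-exo attack of the carboxylate oxygen on the allyl unit that leaves the double bond exocyclic at C4. The new stereocentre C3 is formed without control (racemate), by design, since step 4 makes it epimerisable and step 5 sets it. Site selectivity on ring A is needed against the innate electrophilic preference for C7 (between the two benzyloxy groups) and is secured by chelation, C4a being the only C–H within reach of the carboxylate; closure at the methyl-bearing allyl terminus and not at CH2 follows the usual preference of oxygen nucleophiles for the more substituted end of a 1-alkyl-2-arylallyl palladium.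

**Step 4**
Reactants: 7 rac-6,8-bis(benzyloxy)-5-methoxy-3-methyl-4-methylideneisochroman-1-one
Product: 9 rac-6,8-bis(benzyloxy)-5-methoxy-3-methylisochromane-1,4-dione, via 6,8-bis(benzyloxy)-4-hydroxy-4-(hydroxymethyl)-5-methoxy-3-methylisochroman-1-one 8 (not isolated)
Conditions: OsO4 (2 mol%), NaIO4 (4 equiv), 2,6-lutidine (2 equiv), dioxane/H2O 3:1, rt
Reagents that add atoms: sodium periodate, [Na+].[O-]I(=O)(=O)=O (terminal oxygen source); OsO4, O=[Os](=O)(=O)=O (catalytic carrier of the oxygen)
Why: Lemieux–Johnson oxidation: OsO4 dihydroxylates the exocyclic 1,1-disubstituted alkene (the only C=C present) and NaIO4 cleaves the diol 8 to the C4 ketone with loss of the helper carbon as formaldehyde, which avoids ozone on the electron-rich ring A; C3 of the product is racemic and labile, as intended.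

**Step 5**
Reactants: 9 rac-6,8-bis(benzyloxy)-5-methoxy-3-methylisochromane-1,4-dione
Product: 10 (3R,4R)-6,8-bis(benzyloxy)-4-hydroxy-5-methoxy-3-methylisochroman-1-one
Conditions: RuCl[(S,S)-TsDPEN](p-cymene) (2 mol%; TsDPEN = N-tosyl-1,2-diphenylethylenediamine), HCO2H/Et3N (5:2), EtOAc, 35 °C
Reagents that add atoms: none
Why: Noyori–Ikariya asymmetric transfer hydrogenation under dynamic kinetic resolution: C3–H, flanked by the C4 ketone and the lactone oxygen O2, should epimerise through the enol under Et3N faster than reduction, the (S,S) catalyst should deliver hydride to the face of the aryl ketone that gives 4R (the spatial sense in which 1-tetralone gives (S)-1-tetralol; here the descriptor is R because C3 outranks C4a), and of the two C3 epimers it should take the one whose methyl group lies anti to the incoming hydride, so that OH and CH3 end up cis (3R).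

**Step 6**
Reactants: 10 (3R,4R)-6,8-bis(benzyloxy)-4-hydroxy-5-methoxy-3-methylisochroman-1-one
Product: 11 (3R,4R)-6,8-bis(benzyloxy)-5-methoxy-3-methyl-1-oxoisochroman-4-yl acetate
Conditions: Ac2O (1.5 equiv), pyridine, DMAP (5 mol%), CH2Cl2, 0 °C to rt
Reagents that add atoms: acetic anhydride, CC(=O)OC(C)=O
Why: DMAP-catalysed acetylation (nucleophilic acyl transfer) of the only free hydroxyl, the secondary C4 alcohol, should proceed with retention at C4 since the C–O bond is not touched.

**Step 7**
Reactants: 11 (3R,4R)-6,8-bis(benzyloxy)-5-methoxy-3-methyl-1-oxoisochroman-4-yl acetate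
Product: 12 (3R,4R)-6,8-dihydroxy-5-methoxy-3-methyl-1-oxoisochroman-4-yl acetate
Conditions: H2 (1 atm), 10% Pd/C, EtOAc, rt, stopped after uptake of 2 equiv H2
Reagents that add atoms: none
Why: Catalytic hydrogenolysis of the two aryl benzyl ethers should be much faster than cleavage of the hindered secondary benzylic acetate at C4 (its ring carries the electron-withdrawing lactone carbonyl ortho to C4a) in a neutral solvent.

**Step 8**
Reactants: 12 (3R,4R)-6,8-dihydroxy-5-methoxy-3-methyl-1-oxoisochroman-4-yl acetate; 13 geranyl bromide ((2E)-1-bromo-3,7-dimethylocta-2,6-diene)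
Product: 14 (3R,4R)-6-{[(2E)-3,7-dimethylocta-2,6-dien-1-yl]oxy}-8-hydroxy-5-methoxy-3-methyl-1-oxoisochroman-4-yl acetate (target)
Conditions: K2CO3 (1.2 equiv), geranyl bromide (1.05 equiv), acetone, rt
Reagents that add atoms: none
Why: Williamson ether synthesis under mild carbonate conditions should alkylate only the C6 phenol, the more acidic one (para to the lactone carbonyl), since the C8 phenol is held in a hydrogen bond to C1=O; SN2 at the primary allylic bromide keeps the E double bond and the acetate survives anhydrous K2CO3.

**Compound list**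
1 | 5-bromo-2,4-dihydroxybenzoic acid | OC(=O)c1cc(Br)c(O)cc1O | starting material
2 | benzyl 2,4-bis(benzyloxy)-5-bromobenzoate | O=C(OCc1ccccc1)c1cc(Br)c(OCc2ccccc2)cc1OCc1ccccc1 | intermediate
3 | methyl 2,4-bis(benzyloxy)-5-bromobenzoate | COC(=O)c1cc(Br)c(OCc2ccccc2)cc1OCc1ccccc1 | intermediate (not isolated)
4 | methyl 2,4-bis(benzyloxy)-5-methoxybenzoate | COC(=O)c1cc(OC)c(OCc2ccccc2)cc1OCc1ccccc1 | intermediate (not isolated)
5 | 2,4-bis(benzyloxy)-5-methoxybenzoic acid | OC(=O)c1cc(OC)c(OCc2ccccc2)cc1OCc1ccccc1 | intermediate
6 | 1,2-butadiene | C=C=CC | starting material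
7 | rac-6,8-bis(benzyloxy)-5-methoxy-3-methyl-4-methylideneisochroman-1-one | COc1c(OCc2ccccc2)cc(OCc2ccccc2)c2c1C(=C)C(C)OC2=O | intermediate
8 | 6,8-bis(benzyloxy)-4-hydroxy-4-(hydroxymethyl)-5-methoxy-3-methylisochroman-1-one (racemic, diastereomer mixture) | COc1c(OCc2ccccc2)cc(OCc2ccccc2)c2c1C(O)(CO)C(C)OC2=O | intermediate (not isolated)
9 | rac-6,8-bis(benzyloxy)-5-methoxy-3-methylisochromane-1,4-dione | COc1c(OCc2ccccc2)cc(OCc2ccccc2)c2c1C(=O)C(C)OC2=O | intermediate
10 | (3R,4R)-6,8-bis(benzyloxy)-4-hydroxy-5-methoxy-3-methylisochroman-1-one | COc1c(OCc2ccccc2)cc(OCc2ccccc2)c2c1[C@@H](O)[C@@H](C)OC2=O | intermediate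
11 | (3R,4R)-6,8-bis(benzyloxy)-5-methoxy-3-methyl-1-oxoisochroman-4-yl acetate | COc1c(OCc2ccccc2)cc(OCc2ccccc2)c2c1[C@@H](OC(C)=O)[C@@H](C)OC2=O | intermediate
12 | (3R,4R)-6,8-dihydroxy-5-methoxy-3-methyl-1-oxoisochroman-4-yl acetate | COc1c(O)cc(O)c2c1[C@@H](OC(C)=O)[C@@H](C)OC2=O | intermediate
13 | geranyl bromide, (2E)-1-bromo-3,7-dimethylocta-2,6-diene | BrC/C=C(\C)CCC=C(C)C | starting material
14 | (3R,4R)-6-{[(2E)-3,7-dimethylocta-2,6-dien-1-yl]oxy}-8-hydroxy-5-methoxy-3-methyl-1-oxoisochroman-4-yl acetate | COc1c(OC/C=C(\C)CCC=C(C)C)cc(O)c2c1[C@@H](OC(C)=O)[C@@H](C)OC2=O | target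

**Totals:** 8 steps; longest linear sequence 8 steps (1 to 14).

**Steps most likely to fail**

Step 3 (Proposed new method). What may go wrong:
- palladation may be slow at the C–H wedged between the carboxylate and the methoxy group;
- the allylpalladium intermediate may lose a β-hydride to give a diene instead of closing;
- C–O closure may occur at the CH2 terminus;
- the exocyclic double bond may migrate into the ring;
- the free acid may simply add across the allene.

Fallback by known chemistry, setting out from 5 and coming back at 7: carboxylate-directed ortho-lithiation (s-BuLi/TMEDA, THF, −78 °C) and an I2 quench would give 4,6-bis(benzyloxy)-2-iodo-3-methoxybenzoic acid F1. Heteroannulation of 1,2-butadiene 6 by this iodide under zerovalent palladium (Pd(OAc)2 5 mol%, PPh3, Na2CO3, Bu4NCl, DMF, 80 °C) then replaces C–H palladation by oxidative addition of the C–I bond and should deliver 7 through the same allylpalladium carboxylate.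

Step 5. What may go wrong:
- epimerisation at C3 may be slower than reduction, which would erode the cis:trans ratio;
- the facial preference of the catalyst may be insufficient or opposite on this peri-substituted ketone;
- the product alcohol may translactonise to the five-membered phthalide.

Fallback, setting out from 9 and coming back at 10: substrate-controlled reduction with NaBH4 (MeOH/CH2Cl2, −78 °C; hydride anti to the C3 methyl) should give the racemic cis alcohol, rac-(3R,4R)-6,8-bis(benzyloxy)-4-hydroxy-5-methoxy-3-methylisochroman-1-one F2. Lipase-catalysed kinetic resolution (Candida antarctica lipase B, vinyl acetate, MTBE) is then expected, by the usual rule for benzo-fused cyclic carbinols, to acetylate the unwanted enantiomer to (3S,4S)-6,8-bis(benzyloxy)-5-methoxy-3-methyl-1-oxoisochroman-4-yl acetate F3 and leave 10 as the unreacted alcohol.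

Step 7. What may go wrong: hydrogenolysis of the benzylic C4–O acetate bond may compete with O-debenzylation.

Fallback, setting out from 10 and coming back at 14, with the acetate introduced after all reductive steps:
- hydrogenolysis of 10 (H2, Pd/C, EtOAc) would give (3R,4R)-4,6,8-trihydroxy-5-methoxy-3-methylisochroman-1-one F4;
- O6-selective alkylation with 13 (K2CO3, acetone) would give (3R,4R)-6-(geranyloxy)-4,8-dihydroxy-5-methoxy-3-methylisochroman-1-one F5;
- exhaustive acetylation (Ac2O, pyridine, DMAP) would give (3R,4R)-6-(geranyloxy)-5-methoxy-3-methyl-1-oxoisochromane-4,8-diyl diacetate F6;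
- aminolysis of the more labile aryl acetate alone (pyrrolidine 1.0 equiv, CH2Cl2, 0 °C) would give 14.

**Further compounds**
F1 | step 3 | 4,6-bis(benzyloxy)-2-iodo-3-methoxybenzoic acid | OC(=O)c1c(I)c(OC)c(OCc2ccccc2)cc1OCc1ccccc1
F2 | step 5 | rac-(3R,4R)-6,8-bis(benzyloxy)-4-hydroxy-5-methoxy-3-methylisochroman-1-one (racemic cis alcohol, both enantiomers) | COc1c(OCc2ccccc2)cc(OCc2ccccc2)c2c1[C@@H](O)[C@@H](C)OC2=O.COc1c(OCc2ccccc2)cc(OCc2ccccc2)c2c1[C@H](O)[C@H](C)OC2=O
F3 | step 5 | (3S,4S)-6,8-bis(benzyloxy)-5-methoxy-3-methyl-1-oxoisochroman-4-yl acetate | COc1c(OCc2ccccc2)cc(OCc2ccccc2)c2c1[C@H](OC(C)=O)[C@H](C)OC2=O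
F4 | step 7 | (3R,4R)-4,6,8-trihydroxy-5-methoxy-3-methylisochroman-1-one | COc1c(O)cc(O)c2c1[C@@H](O)[C@@H](C)OC2=O
F5 | step 7 | (3R,4R)-6-(geranyloxy)-4,8-dihydroxy-5-methoxy-3-methylisochroman-1-one | COc1c(OC/C=C(\C)CCC=C(C)C)cc(O)c2c1[C@@H](O)[C@@H](C)OC2=O
F6 | step 7 | (3R,4R)-6-(geranyloxy)-5-methoxy-3-methyl-1-oxoisochromane-4,8-diyl diacetate | COc1c(OC/C=C(\C)CCC=C(C)C)cc(OC(C)=O)c2c1[C@@H](OC(C)=O)[C@@H](C)OC2=O
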